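**Retrosynthetic overview**
1. Numbering: C1 (carbinol), C2 (syringyl CH), O3, C4, C5 (fusion CH), C6 (guaiacyl CH), O7, C8; ring A = C1–C2–O3–C4–C5, ring B = C1–C5–C6–O7–C8; the target is (1S,2R,5R,6S) in this numbering.
2. The route rests on C6: it is a benzylic ether carbon whose C–H lies 1,5 to C5 along C5–C1–C8–O7–C6. C5–C6 is therefore cut back to a carbenoid at C5 of a ring A α-diazo lactone (C4 as carbonyl) inserting into a vanillyl ether, which closes ring B cis onto ring A and fixes C5.
3. The diazo lactone comes from a (4S,5R)-hydroxy lactone: Horner–Wadsworth–Emmons arylidene succinate, allylic alcohol, Sharpless epoxidation (C1), invertive lactonisation (C2), then vanillyl ether, O-silylation and diazo transfer.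
4. After the insertion the lactone is reduced and ring A re-closed as the ether; ring B is then opened at C6–O7 by thiolysis and re-closed through the guaiacyl quinone methide, which sets C6 exo under kinetic control.
5. Ring order: ring A (lactone), ring B (insertion), ring A (ether), ring B (re-cast at C6–O7).

Key step: step 11

Remark on the chemistry: closely related diazolactone insertions place the new aryl on the concave face (endo), so 17 is drawn as the 6-endo epimer; the route does not depend on this, because steps 14 to 16 erase and reset C6.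
Abbreviations: ArS = 3,5-dimethoxy-4-(triisopropylsilyloxy)phenyl; ArG = 3-methoxy-4-(triisopropylsilyloxy)phenyl.

**Route**

Step 1
Reactants: 1 syringaldehyde
Product: 2 3,5-dimethoxy-4-(triisopropylsilyloxy)benzaldehyde
Conditions: iPr3SiCl, imidazole, DMF, rt to 40 °C
Reagents that add atoms: chlorotriisopropylsilane, CC(C)[Si](Cl)(C(C)C)C(C)C
Why: Imidazole-promoted silylation masks the phenol as a TIPS ether, which should survive hydride, amide base and Lewis acid and leave with fluoride at the end.

Step 2
Reactants: 3 trimethyl phosphonoacetate; 4 tert-butyl bromoacetate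
Product: 5 4-tert-butyl 1-methyl 2-(dimethoxyphosphoryl)butanedioate
Conditions: NaH, THF, 0 °C; then 4, rt
Reagents that add atoms: none
Why: SN2 C-alkylation of the phosphonoacetate anion gives the phosphonosuccinate with the two carboxyls already differentiated as methyl and tert-butyl esters.

Step 3
Reactants: 5 phosphonosuccinate; 2 silylated syringaldehyde
Product: 6 4-tert-butyl 1-methyl (2E)-2-(ArS-methylidene)butanedioate
Conditions: NaH, THF, 0 °C to rt
Reagents that add atoms: none
Why: Horner–Wadsworth–Emmons olefination should give the E-alkene (aryl trans to CO2Me) under conditions that spare the aryl silyl ether, which the alkoxide of a Stobbe condensation would not.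

Step 4
Reactants: 6 arylidene succinate
Product: 7 tert-butyl (3E)-4-ArS-3-(hydroxymethyl)but-3-enoate
Conditions: iBu2AlH (2.2 equiv), CH2Cl2, −78 °C; Rochelle salt
Reagents that add atoms: none
Why: iBu2AlH at low temperature should reduce the conjugated methyl ester to the allylic alcohol and leave the hindered tert-butyl ester, which also cannot lactonise onto the new hydroxyl.

Step 5
Reactants: 7 allylic alcohol
Product: 9 (4S,5R)-5-ArS-4-hydroxy-4-(hydroxymethyl)oxolan-2-one, via epoxy alcohol 8 (not isolated)
Conditions: Ti(OiPr)4 (cat.), L-(+)-diethyl tartrate, tBuOOH, 4 Å MS, CH2Cl2, −20 °C; then CF3CO2H, CH2Cl2, 0 °C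
Reagents that add atoms: tert-butyl hydroperoxide, CC(C)(C)OO
Why: Sharpless asymmetric epoxidation with the L-(+)-tartrate should give the (2S,3S)-epoxy alcohol 8 (sets C1), and acid then lets the ester carbonyl open the epoxide at the benzylic carbon with inversion (five-membered lactone, loss of isobutene), which sets C2 with the aryl cis to the tertiary OH.

Step 6
Reactants: 10 vanillyl alcohol
Product: 11 (3-methoxy-4-(triisopropylsilyloxy)phenyl)methanol
Conditions: NaH (1.0 equiv), THF, 0 °C; iPr3SiCl
Reagents that add atoms: chlorotriisopropylsilane, CC(C)[Si](Cl)(C(C)C)C(C)C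
Why: One equivalent of base forms only the phenoxide, which is silylated in preference to the neutral benzylic alcohol.

Step 7
Reactants: 11 silylated vanillyl alcohol
Product: 12 ArG-methyl 2,2,2-trichloroacetimidate
Conditions: Cl3CCN, DBU (cat.), CH2Cl2, 0 °C; used crude
Reagents that add atoms: trichloroacetonitrile, N#CC(Cl)(Cl)Cl
Why: Base-catalysed addition of the alcohol to the nitrile gives the imidate, a benzyl donor that is activated by acid and needs no base.

Step 8
Reactants: 9 hydroxy lactone; 12 imidate
Product: 13 (4S,5R)-5-ArS-4-hydroxy-4-(ArG-methoxymethyl)oxolan-2-one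
Conditions: camphorsulfonic acid (cat.), CH2Cl2, 0 °C to rt
Reagents that add atoms: none
Why: Acid-catalysed trichloroacetimidate etherification should alkylate the primary hydroxyl (the tertiary one is too hindered), and the base-free conditions avoid translactonisation of the hydroxymethyl lactone.

Step 9
Reactants: 13 vanillyl ether lactone
Product: 14 (4S,5R)-5-ArS-4-(ArG-methoxymethyl)-4-(triethylsilyloxy)oxolan-2-one
Conditions: Et3SiOTf, 2,6-lutidine, CH2Cl2, 0 °C
Reagents that add atoms: triethylsilyl trifluoromethanesulfonate, CC[Si](CC)(CC)OS(=O)(=O)C(F)(F)F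
Why: Silyl triflate silylation caps the tertiary alcohol, removing the O–H that could quench the carbenoid.

Step 10
Reactants: 14 silylated lactone
Product: 16 (4S,5R)-3-diazo-5-ArS-4-(ArG-methoxymethyl)-4-(triethylsilyloxy)oxolan-2-one, via trifluoroacetyl lactone 15 (not isolated)
Conditions: LiN(SiMe3)2, THF, −78 °C; CF3CO2CH2CF3; then MeSO2N3, Et3N, H2O (1 equiv), MeCN, rt
Reagents that add atoms: methanesulfonyl azide, CS(=O)(=O)N=[N+]=[N-]
Why: Regitz-type deacylative diazo transfer: the lithium enolate is C-trifluoroacetylated to 15, whose activated methine takes the diazo group from the sulfonyl azide with loss of the trifluoroacetyl group, and the low temperature should keep the β-silyloxy enolate from eliminating.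

Step 11
Reactants: 16 α-diazo lactone
Product: 17 (1S,2R,5R,6R)-2-ArS-6-ArG-1-(triethylsilyloxy)-3,7-dioxabicyclo[3.3.0]octan-4-one (syringyl exo and guaiacyl endo)
Conditions: Rh2(OAc)4 (2 mol%), CH2Cl2, reflux, slow addition of 16
Reagents that add atoms: none
Why: Rh2(OAc)4 expels N2 from 16 to give the electrophilic carbenoid at C5, which inserts into the C6–H bond of the vanillyl ether through a concerted three-centre transition state; the closest known reaction is the intramolecular 1,5 C–H insertion of α-diazo-γ-butyrolactones into benzylic ethers to give furofuranones. Ring B closes as a five-membered ring by C5–C6 bond formation across the tether C1–C8–O7–C6. C5 is controlled by the tether, since the C8 arm sits on one face of the lactone and the fusion can only be cis, with H5 syn to the C1 oxygen. C6 is controlled by the chair-like transition state that includes rhodium, where the aryl lies pseudo-equatorial and away from the ligand wall; this should place it on the concave face (cis to the C4 carbonyl), the opposite of what the target needs, hence the later reset. The step needs site selectivity for C6–H, which is the only C–H that is both 1,5 to the carbenoid and activated by an ether oxygen and an electron-rich arene; C1 is quaternary so no 1,2-hydride shift can compete, and the silylated tertiary oxygen offers no O–H.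

Step 12
Reactants: 17 furofuranone
Product: 18 ring B diol (C4 as CH2OH; C2 as the free benzylic carbinol)
Conditions: LiAlH4, THF, 0 °C
Reagents that add atoms: none
Why: Hydride reduction of the lactone to the 1,4-diol should leave the ethers and hindered silyl groups alone, and no stereocentre is touched.

Step 13
Reactants: 18 diol
Product: 20 (1S,2R,5R,6R)-2-ArS-6-ArG-1-(triethylsilyloxy)-3,7-dioxabicyclo[3.3.0]octane, via primary tosylate 19 (not isolated)
Conditions: TsCl, Et3N, DMAP (cat.), CH2Cl2, 0 °C; then NaH, THF, 0 °C to rt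
Reagents that add atoms: none
Why: Selective sulfonylation of the primary hydroxyl followed by intramolecular Williamson etherification (5-exo-tet) by the C2 alkoxide re-closes ring A, and C2 is retained because its C–O bond is never broken.

Step 14
Reactants: 20 6-endo furofuran
Product: 21 ring A oxolane with C5 carrying CH(SPh)ArG and C1 carrying CH2OH (both C6 epimers; taken on together)
Conditions: PhSH (5 equiv), BF3·OEt2 (1.2 equiv), CH2Cl2, −78 °C
Reagents that add atoms: benzenethiol, Sc1ccccc1
Why: Lewis-acid thiolysis of the p-silyloxybenzylic ether: C6–O7 ionises and the thiol captures the cation irreversibly, while C2–O3 should be held back by the β-oxygen on C1, the quaternary neighbour and the weaker, twisted donor of the syringyl ring; the C6 configuration is erased on purpose.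

Step 15
Reactants: 21 thioether
Product: 22 benzylic phenyl sulfone (both C6 epimers)
Conditions: mCPBA (2.2 equiv), NaHCO3, CH2Cl2, 0 °C
Reagents that add atoms: 3-chloroperoxybenzoic acid, OOC(=O)c1cccc(Cl)c1
Why: Chemoselective oxidation of the sulfide to the sulfone turns sulfur into a leaving group for a phenoxide-triggered 1,6-elimination.

Step 16
Reactants: 22 sulfone
Product: 24 fraxiresinol, via quinone methide 23 (not isolated)
Conditions: Bu4NF (5 equiv), THF, 0 °C to rt
Reagents that add atoms: none
Why: Fluoride removes the two TIPS groups and the TES group, the guaiacyl phenoxide expels benzenesulfinate to give quinone methide 23, and the C8 hydroxyl adds to C6 (intramolecular oxa-1,6-addition, the closure by which resinol lignans form) with allylic strain keeping H5 rather than C4 in the methide plane, so the aryl should end exo under kinetic, non-acidic conditions from either C6 epimer of 22.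

**Compound list**
1 | syringaldehyde | COc1cc(C=O)cc(OC)c1O | starting material
2 | 3,5-dimethoxy-4-(triisopropylsilyloxy)benzaldehyde | COc1cc(C=O)cc(OC)c1O[Si](C(C)C)(C(C)C)C(C)C | intermediate
3 | trimethyl phosphonoacetate | COC(=O)CP(=O)(OC)OC | starting material
4 | tert-butyl bromoacetate | CC(C)(C)OC(=O)CBr | starting material
5 | 4-tert-butyl 1-methyl 2-(dimethoxyphosphoryl)butanedioate (racemic) | COC(=O)C(CC(=O)OC(C)(C)C)P(=O)(OC)OC | intermediate
6 | 4-tert-butyl 1-methyl (2E)-2-(ArS-methylidene)butanedioate | COC(=O)/C(CC(=O)OC(C)(C)C)=C/c1cc(OC)c(O[Si](C(C)C)(C(C)C)C(C)C)c(OC)c1 | intermediate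
7 | tert-butyl (3E)-4-ArS-3-(hydroxymethyl)but-3-enoate | OC/C(CC(=O)OC(C)(C)C)=C/c1cc(OC)c(O[Si](C(C)C)(C(C)C)C(C)C)c(OC)c1 | intermediate
8 | tert-butyl 2-[(2S,3S)-3-ArS-2-(hydroxymethyl)oxiran-2-yl]acetate | OC[C@]1(CC(=O)OC(C)(C)C)O[C@H]1c1cc(OC)c(O[Si](C(C)C)(C(C)C)C(C)C)c(OC)c1 | intermediate
9 | (4S,5R)-5-ArS-4-hydroxy-4-(hydroxymethyl)oxolan-2-one | C1C(=O)O[C@H](c2cc(OC)c(O[Si](C(C)C)(C(C)C)C(C)C)c(OC)c2)[C@@]1(O)CO | intermediate
10 | vanillyl alcohol | COc1cc(CO)ccc1O | starting material
11 | (3-methoxy-4-(triisopropylsilyloxy)phenyl)methanol | COc1cc(CO)ccc1O[Si](C(C)C)(C(C)C)C(C)C | intermediate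
12 | ArG-methyl 2,2,2-trichloroacetimidate | COc1cc(COC(=N)C(Cl)(Cl)Cl)ccc1O[Si](C(C)C)(C(C)C)C(C)C | intermediate
13 | (4S,5R)-5-ArS-4-hydroxy-4-(ArG-methoxymethyl)oxolan-2-one | C1C(=O)O[C@H](c2cc(OC)c(O[Si](C(C)C)(C(C)C)C(C)C)c(OC)c2)[C@@]1(O)COCc1ccc(O[Si](C(C)C)(C(C)C)C(C)C)c(OC)c1 | intermediate
14 | (4S,5R)-5-ArS-4-(ArG-methoxymethyl)-4-(triethylsilyloxy)oxolan-2-one | C1C(=O)O[C@H](c2cc(OC)c(O[Si](C(C)C)(C(C)C)C(C)C)c(OC)c2)[C@@]1(O[Si](CC)(CC)CC)COCc1ccc(O[Si](C(C)C)(C(C)C)C(C)C)c(OC)c1 | intermediate
15 | 3-(trifluoroacetyl) derivative of 14 (C3 epimers or enol) | O=C(C1C(=O)O[C@H](c2cc(OC)c(O[Si](C(C)C)(C(C)C)C(C)C)c(OC)c2)[C@@]1(O[Si](CC)(CC)CC)COCc1ccc(O[Si](C(C)C)(C(C)C)C(C)C)c(OC)c1)C(F)(F)F | intermediate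
16 | (4S,5R)-3-diazo-5-ArS-4-(ArG-methoxymethyl)-4-(triethylsilyloxy)oxolan-2-one | [N-]=[N+]=C1C(=O)O[C@H](c2cc(OC)c(O[Si](C(C)C)(C(C)C)C(C)C)c(OC)c2)[C@@]1(O[Si](CC)(CC)CC)COCc1ccc(O[Si](C(C)C)(C(C)C)C(C)C)c(OC)c1 | intermediate
17 | (1S,2R,5R,6R)-2-ArS-6-ArG-1-(triethylsilyloxy)-3,7-dioxabicyclo[3.3.0]octan-4-one (cis-fused; 2-exo, 6-endo) | COc1cc([C@@H]2OC[C@]3(O[Si](CC)(CC)CC)[C@@H](c4cc(OC)c(O[Si](C(C)C)(C(C)C)C(C)C)c(OC)c4)OC(=O)[C@H]23)ccc1O[Si](C(C)C)(C(C)C)C(C)C | intermediate
18 | diol from 17: ring B oxolane with C5–CH2OH cis to ArG at C6, and C1 carrying OSiEt3 and the CH(OH)ArS carbinol | COc1cc([C@@H]2OC[C@](O[Si](CC)(CC)CC)([C@H](O)c3cc(OC)c(O[Si](C(C)C)(C(C)C)C(C)C)c(OC)c3)[C@@H]2CO)ccc1O[Si](C(C)C)(C(C)C)C(C)C | intermediate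
19 | primary 4-toluenesulfonate of 18 | COc1cc([C@@H]2OC[C@](O[Si](CC)(CC)CC)([C@H](O)c3cc(OC)c(O[Si](C(C)C)(C(C)C)C(C)C)c(OC)c3)[C@@H]2COS(=O)(=O)c2ccc(C)cc2)ccc1O[Si](C(C)C)(C(C)C)C(C)C | intermediate
20 | (1S,2R,5R,6R)-2-ArS-6-ArG-1-(triethylsilyloxy)-3,7-dioxabicyclo[3.3.0]octane (6-endo) | COc1cc([C@@H]2OC[C@]3(O[Si](CC)(CC)CC)[C@@H](c4cc(OC)c(O[Si](C(C)C)(C(C)C)C(C)C)c(OC)c4)OC[C@H]23)ccc1O[Si](C(C)C)(C(C)C)C(C)C | intermediate
21 | ring-B-opened thioether: ring A oxolane, C5–CH(SPh)ArG, C1–CH2OH (C6 epimers) | COc1cc(C(Sc2ccccc2)[C@H]2CO[C@H](c3cc(OC)c(O[Si](C(C)C)(C(C)C)C(C)C)c(OC)c3)[C@@]2(O[Si](CC)(CC)CC)CO)ccc1O[Si](C(C)C)(C(C)C)C(C)C | intermediate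
22 | sulfone of 21 (C6 epimers) | COc1cc(C([C@H]2CO[C@H](c3cc(OC)c(O[Si](C(C)C)(C(C)C)C(C)C)c(OC)c3)[C@@]2(O[Si](CC)(CC)CC)CO)S(=O)(=O)c2ccccc2)ccc1O[Si](C(C)C)(C(C)C)C(C)C | intermediate
23 | desilylated guaiacyl p-quinone methide (C6 as the methide carbon; C8–OH free) | COC1=CC(=C[C@H]2CO[C@H](c3cc(OC)c(O)c(OC)c3)[C@@]2(O)CO)C=CC1=O | intermediate
24 | fraxiresinol, (1S,2R,5R,6S) in the numbering above | COc1cc([C@H]2OC[C@]3(O)[C@@H](c4cc(OC)c(O)c(OC)c4)OC[C@H]23)ccc1O | target

**Step count**
Total: 16 steps. Longest linear sequence: 13 steps (1, 3, 4, 5, 8, 9, 10, 11, 12, 13, 14, 15, 16).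

**Steps most likely to fail, with fallbacks**

Step 11. The carbenoid may be diverted from C–H insertion: attack on one of the electron-rich arenes, hydride transfer from the ether followed by fragmentation, or carbene dimerisation. The fallback makes the same C5–C6 bond without a carbenoid and sets out from 14. DDQ in CH2Cl2/MeOH should oxidise the vanillyl ether C–H and give the mixed methyl acetal F1. LiN(iPr)2 and Me3SiCl at −78 °C should then give the silyl ketene acetal F2. Catalytic Me3SiOTf at −78 °C would ionise the acetal to the aryl oxocarbenium ion, which the ketene acetal carbon attacks (intramolecular Mukaiyama-type addition), closing ring B and returning to 17. Whichever way C6 falls, it is reset in steps 14 to 16.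

Step 14. Site selectivity of the ionisation may be lost: the C2–O3 ether may open as well, a silyl ether may be cleaved, or the cation may be captured by the syringyl ring in a Friedel–Crafts closure. The fallback gives up ring opening and sets out from 20. Bu4NF would give 6-epi-fraxiresinol F3. A catalytic acid (camphorsulfonic acid, CH2Cl2) would then epimerise C6 through the benzylic cation toward an equilibrium mixture, from which 24 is separated and F3 recycled. This is thermodynamic, not kinetic, control, and the route is rejoined at 24.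

Step 16. The quinone methide may tautomerise to the styrene or add water or fluoride before the ring closes, or facial control may be incomplete. The fallback sets out from thioether 21 (before oxidation) and closes ring B through a cation instead of a quinone methide. MeOTf with 2,6-di-tert-butyl-4-methylpyridine in CH2Cl2 at −40 °C would S-methylate; the sulfonium ionises and O7 captures the cation under buffered conditions to give the 6-exo furofuran tris-silyl ether F4. Bu4NF then returns to 24.

**Further compounds**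
F1 | step 11 | mixed methyl acetal of 14 (vanillyl CH2 replaced by CH(OMe); acetal epimers) | C1C(=O)O[C@H](c2cc(OC)c(O[Si](C(C)C)(C(C)C)C(C)C)c(OC)c2)[C@@]1(O[Si](CC)(CC)CC)COC(OC)c1ccc(O[Si](C(C)C)(C(C)C)C(C)C)c(OC)c1
F2 | step 11 | trimethylsilyl ketene acetal of F1 | C[Si](C)(C)OC1=C[C@](O[Si](CC)(CC)CC)(COC(OC)c2ccc(O[Si](C(C)C)(C(C)C)C(C)C)c(OC)c2)[C@@H](c2cc(OC)c(O[Si](C(C)C)(C(C)C)C(C)C)c(OC)c2)O1
F3 | step 14 | 6-epi-fraxiresinol | COc1cc([C@@H]2OC[C@]3(O)[C@@H](c4cc(OC)c(O)c(OC)c4)OC[C@H]23)ccc1O
F4 | step 16 | (1S,2R,5R,6S)-2-ArS-6-ArG-1-(triethylsilyloxy)-3,7-dioxabicyclo[3.3.0]octane (6-exo) | COc1cc([C@H]2OC[C@]3(O[Si](CC)(CC)CC)[C@@H](c4cc(OC)c(O[Si](C(C)C)(C(C)C)C(C)C)c(OC)c4)OC[C@H]23)ccc1O[Si](C(C)C)(C(C)C)C(C)C
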